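A small charge of free catalyst has to sort a racemate, while partner, the limiting reagent of this flask, arrives in portions and has two other ways to go.

    partner + free catalyst + left-handed substrate → free catalyst + left-handed product (k1 = 9.0 /M²/min)
    partner + free catalyst + right-handed substrate → free catalyst + right-handed product (k2 = 3.1 /M²/min)
    partner + free catalyst → spent catalyst (k3 = 0.10 /M/min)
    2 partner → homo dimer (k4 = 0.058 /M/min)

left-handed substrate 0.10 M; partner 0.100 M (in portions, 4); free catalyst 15 mM; right-handed substrate 0.10 M; time 6.0 h; the portions of partner follow each other after 30 min, the first at the start

- free catalyst is single-handed; left-handed substrate and right-handed substrate are mirror images of each other, charged as a racemate, each of them at the stated concentration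
- a doubled species enters its step squared and goes two at a time
- the reaction counts as stopped when no species that holds the left-handed substrate and right-handed substrate together changes by six tenths of a point or more over the second half of the time
- run time (flask): 6.0 h

* why nothing more happens at 6.0 h, or that something still does (all of the left-handed substrate has reacted / the partner has run out first / forward and back rates have come level / no working catalyst is left / it is still moving)
* conversion of left-handed substrate and right-handed substrate together at 6.0 h
* amount of left-handed product at 6.0 h, in percent of the left-handed substrate and right-handed substrate together charged
* amount of right-handed substrate at 6.0 h, in percent of the left-handed substrate and right-handed substrate together charged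
* amount of left-handed product if the flask were left three thousand times as long, in percent of the left-handed substrate and right-handed substrate together charged

We follow the part of the consumed partner that ends in a product. Per partner, the way to product runs at a pull (each substrate times its constant, summed) times free catalyst. The way to spent catalyst runs at its constant times free catalyst, and the way to homo dimer at twice its constant times partner.

With no partner lost, the charge of this flask allows a conversion of 50.0%. For a tighter upper bound we hold the pull at its charge value 1.21 /M/min, since the substrates are only used up, and count no homo dimer. That gives a part of 92.4% and a conversion of 46.2%. For a lower mark, a rough guess and not a strict bound, we halve the pull and free catalyst and take two portions of partner of 25.0 mM each, which gives 40.9% and 20.4%.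

Our own figure replaces the curves by their means. The partner can consume half of the substrates, so the pull may end near half its charge value; we guess the same for free catalyst and set both midway: 0.907 /M/min and 11.2 mM. With one portion of partner, that gives 71.7% for the useful share, the consumed partner that ends in a product. The conversion is then 35.9% once the partner is consumed, but this reckoning has no clock in it.

The forecast says it is still moving, with conversion 33% (30% to 36%), left-handed product 23.3%, right-handed substrate 40.2% and a long-run left-handed product of 25%. Of the partner it says that “about a fifth of it goes to the dimer and a few percent kills catalyst”. Its conversion lies inside our marks, below our figure.

The simulation gives it is still moving, with conversion 34.1%, left-handed product 24.0%, right-handed substrate 39.9% and a long-run left-handed product of 25.1%. Partner stands at 4.0% after 6.00 h. The useful share read from this is 71.1%, against 71.7% reckoned.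

The neighbour flask takes 0.17 M of partner, so its portions are 42.5 mM, and the pull and free catalyst of the first flask, held unchanged, give a useful share of 62.8%. Its conversion is 44.2% with partner left at 6.3%, so its useful share reads 55.5%, lower than in the first flask and lower than reckoned. Its free catalyst stood at 30.5% after 6.00 h, against 51.5% in the first flask.

(The numbers were drawn at random within sensible limits; the rest is arithmetic.)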